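**Plan**

- Ring A (the 3-methoxyphenyl ring: C1 carries the CH2CH2 bridge, C3 the OMe, C2 between them is unsubstituted) has its only oxygen meta to its only carbon substituent. This is the pattern of a 6-alkylsalicylate that has lost CO2 from C2, so the ring is cut at C1–C2 and C4–C5. C2–C3–C4 come from the bis-silyl dienol ether of methyl acetoacetate, and C5–C6–C1 from a β-ethoxy enone.
- The enone is traced back through an ynone (C1–C6 bond, ethynyl Grignard on a Weinreb amide). The remaining cuts are the C=C precursor of the ring C–ring D bridge (Wittig), the ring B oxygen–ring C bond (SNAr on 4-fluorobenzaldehyde) and the Cα=Cβ precursor of the ring B side chain (Wittig).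
- Forward: ring D phosphonium salt; ring B aldehyde to cinnamoyl Weinreb amide; diaryl ether (ring C joined); stilbene (ring D joined); one hydrogenation saturating both bridges; ynone; ethoxy enone; ring A built last by cyclocondensation; then CO2Me removed, OH methylated, benzyl ethers cleaved.
- Stereochemistry: none to set. Alkene geometries of intermediates are erased by hydrogenation or aromatisation.

Key step: step 12

Remark: the target has no stereocentre and no stereogenic double bond, so it is a single achiral compound and needs no stereocontrol.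
Remark: 4-(benzyloxy)-3-hydroxybenzaldehyde 5 and the amide ylide 6 are taken as catalogue compounds.

**Route**

Step 1
Reactants: 1 2,5-dihydroxybenzaldehyde
Product: 2 2,5-bis(benzyloxy)benzaldehyde
Conditions: BnBr (2.4 equiv), K2CO3 (3 equiv), DMF, 60 °C
Reagents that add atoms: benzyl bromide, BrCc1ccccc1
Why: Williamson O-alkylation of both phenols (the hydrogen-bonded 2-OH needs warm DMF); benzyl is chosen because it should survive base, heat and low-temperature TiCl4 and leaves by hydrogenolysis without touching an aryl methyl ether.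

Step 2
Reactants: 2 2,5-bis(benzyloxy)benzaldehyde
Product: 3 [2,5-bis(benzyloxy)phenyl]methanol
Conditions: NaBH4, MeOH/THF, 0 °C
Reagents that add atoms: none
Why: Borohydride reduction of an aromatic aldehyde is chemoselective and leaves the benzyl ethers alone.

Step 3
Reactants: 3 [2,5-bis(benzyloxy)phenyl]methanol
Product: 4 {[2,5-bis(benzyloxy)phenyl]methyl}triphenylphosphonium bromide
Conditions: PPh3·HBr, MeCN, reflux
Reagents that add atoms: triphenylphosphine hydrobromide, Br.c1ccc(cc1)P(c1ccccc1)c1ccccc1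
Why: The electron-rich benzylic alcohol is activated by the acidic salt and captured by triphenylphosphine (SN1/SN2 at the benzylic carbon), a direct alcohol-to-phosphonium conversion that avoids a separate bromide.

Step 4
Reactants: 5 4-(benzyloxy)-3-hydroxybenzaldehyde; 6 N-methoxy-N-methyl-2-(triphenylphosphoranylidene)acetamide
Product: 7 (E)-3-[4-(benzyloxy)-3-hydroxyphenyl]-N-methoxy-N-methylprop-2-enamide
Conditions: 6 (1.2 equiv), toluene, 90 °C
Reagents that add atoms: none
Why: Wittig olefination with a stabilised amide ylide tolerates the free phenol, gives the E-enamide and installs the ring B three-carbon chain already at the Weinreb amide oxidation level needed in step 8.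

Step 5
Reactants: 7 (E)-3-[4-(benzyloxy)-3-hydroxyphenyl]-N-methoxy-N-methylprop-2-enamide; 8 4-fluorobenzaldehyde
Product: 9 (E)-3-[4-(benzyloxy)-3-(4-formylphenoxy)phenyl]-N-methoxy-N-methylprop-2-enamide
Conditions: 8 (1.2 equiv), K2CO3, DMF, 120 °C
Reagents that add atoms: none
Why: SNAr, in which the phenoxide of 7 displaces fluoride para to the formyl group through a Meisenheimer intermediate; the formyl group then serves as the handle for ring D.

Step 6
Reactants: 4 {[2,5-bis(benzyloxy)phenyl]methyl}triphenylphosphonium bromide; 9 (E)-3-[4-(benzyloxy)-3-(4-formylphenoxy)phenyl]-N-methoxy-N-methylprop-2-enamide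
Product: 11 (E)-3-[4-(benzyloxy)-3-(4-{2-[2,5-bis(benzyloxy)phenyl]ethenyl}phenoxy)phenyl]-N-methoxy-N-methylprop-2-enamide (E/Z mixture at the stilbene bond), via phosphonium ylide 10 (not isolated)
Conditions: 4 (1.2 equiv), KOtBu, THF, 0 °C; then 9, 0 °C → rt
Reagents that add atoms: none
Why: Wittig olefination of the aromatic aldehyde by the semi-stabilised benzylic ylide joins ring D to ring C; the enamide should not compete with the aldehyde, and the E/Z mixture is irrelevant because the bond is saturated in step 7.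

Step 7
Reactants: 11 (E)-3-[4-(benzyloxy)-3-(4-{2-[2,5-bis(benzyloxy)phenyl]ethenyl}phenoxy)phenyl]-N-methoxy-N-methylprop-2-enamide
Product: 12 3-[4-(benzyloxy)-3-(4-{2-[2,5-bis(benzyloxy)phenyl]ethyl}phenoxy)phenyl]-N-methoxy-N-methylpropanamide
Conditions: H2 (1 atm), 10% Pd/C, Ph2S (cat.), EtOAc, rt
Reagents that add atoms: none
Why: Catalytic hydrogenation on sulfide-moderated palladium saturates conjugated alkenes while benzylic C–O hydrogenolysis and N–O cleavage are suppressed, so both bridges should be reduced in one operation with the three benzyl ethers kept.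

Step 8
Reactants: 12 3-[4-(benzyloxy)-3-(4-{2-[2,5-bis(benzyloxy)phenyl]ethyl}phenoxy)phenyl]-N-methoxy-N-methylpropanamide; 13 ethynylmagnesium bromide
Product: 14 5-[4-(benzyloxy)-3-(4-{2-[2,5-bis(benzyloxy)phenyl]ethyl}phenoxy)phenyl]pent-1-yn-3-one
Conditions: 13 (3 equiv, THF solution), THF, 0 °C → rt; inverse quench into cold 1 M HCl
Reagents that add atoms: none
Why: Weinreb ketone synthesis, in which the alkynyl Grignard adds once to give a chelated tetrahedral intermediate that collapses to the ynone only on quench; quenching into acid protonates the released N,O-dimethylhydroxylamine before it can add to the ynone.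

Step 9
Reactants: 14 5-[4-(benzyloxy)-3-(4-{2-[2,5-bis(benzyloxy)phenyl]ethyl}phenoxy)phenyl]pent-1-yn-3-one
Product: 15 (E)-5-[4-(benzyloxy)-3-(4-{2-[2,5-bis(benzyloxy)phenyl]ethyl}phenoxy)phenyl]-1-ethoxypent-1-en-3-one
Conditions: EtOH (5 equiv), DABCO (10 mol%), CH2Cl2, 0 °C → rt
Reagents that add atoms: ethanol, CCO
Why: Amine-catalysed oxa-Michael addition of ethanol to the terminal ynone gives the E β-ethoxy enone and should stop there because the vinylogous ester is a much poorer acceptor; this entry is preferred to acylating ethyl vinyl ether with the enolisable acid chloride, which would divert through the ketene to a cyclobutanone.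

Step 10
Reactants: 16 methyl acetoacetate
Product: 17 methyl 3-(trimethylsilyloxy)but-2-enoate (E isomer drawn; geometry of no consequence)
Conditions: TMSCl, Et3N, toluene, rt; filter, distil
Reagents that add atoms: chlorotrimethylsilane, C[Si](C)(C)Cl
Why: O-silylation of the enolised β-keto ester with a silyl chloride and a tertiary amine is the standard route to its silyl enol ether.

Step 11
Reactants: 17 methyl 3-(trimethylsilyloxy)but-2-enoate
Product: 18 1-methoxy-1,3-bis(trimethylsilyloxy)buta-1,3-diene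
Conditions: LDA (commercial solution), THF, −78 °C; TMSCl, −78 °C → rt; non-aqueous work-up, used fresh
Reagents that add atoms: chlorotrimethylsilane, C[Si](C)(C)Cl
Why: Kinetic γ-deprotonation gives the extended ester enolate, which is O-silylated to the 1,3-bis(silyloxy)diene, a masked acetoacetate dianion.

Step 12
Reactants: 15 (E)-5-[4-(benzyloxy)-3-(4-{2-[2,5-bis(benzyloxy)phenyl]ethyl}phenoxy)phenyl]-1-ethoxypent-1-en-3-one; 18 1-methoxy-1,3-bis(trimethylsilyloxy)buta-1,3-diene
Product: 19 methyl 2-{2-[4-(benzyloxy)-3-(4-{2-[2,5-bis(benzyloxy)phenyl]ethyl}phenoxy)phenyl]ethyl}-6-hydroxybenzoate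
Conditions: 18 (1.5 equiv), TiCl4 (1.1 equiv), CH2Cl2, −78 → 20 °C; then 10% aq. HCl
Reagents that add atoms: none
Why: TiCl4 activates the vinylogous ester 15, the terminal CH2 carbon of diene 18 adds in Mukaiyama–Michael fashion to the ethoxy-bearing carbon (forming C4–C5 of ring A) with loss of ethoxide, and the remaining silyl enol ether carbon alpha to the ester then attacks the titanium-bound ketone (forming C1–C2) before loss of water aromatises the ring. The closest known reaction type is the formal [3+3] cyclocondensation of 1,3-bis(silyloxy)-1,3-dienes with 3-alkoxy-2-en-1-ones or β-keto acetals, which gives 6-substituted salicylates. Ring A closes by a 6-(enolexo)-exo-trig aldol addition followed by dehydration. No stereocentre is formed and the E geometry of 15 is lost in the aromatic product. The step needs regioselectivity, and the ethoxy leaving group secures it by making the β-carbon the acetal-like, most electrophilic site for the most nucleophilic (terminal) diene carbon, so the chain ends up ortho to the ester and meta to the hydroxyl; the reversed sense would give the 4-alkyl salicylate, which would reach the same phenol 21 after decarboxylation. The benzyl and diaryl ethers carry no chelating carbonyl and should tolerate TiCl4 over this temperature range.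

Step 13
Reactants: 19 methyl 2-{2-[4-(benzyloxy)-3-(4-{2-[2,5-bis(benzyloxy)phenyl]ethyl}phenoxy)phenyl]ethyl}-6-hydroxybenzoate
Product: 20 2-{2-[4-(benzyloxy)-3-(4-{2-[2,5-bis(benzyloxy)phenyl]ethyl}phenoxy)phenyl]ethyl}-6-hydroxybenzoic acid
Conditions: KOH (excess), EtOH/THF/H2O, reflux; then aq. HCl to pH 2
Reagents that add atoms: potassium hydroxide, [K+].[OH-]
Why: Saponification of the hindered salicylate ester under forcing aqueous hydroxide, to which the benzyl and diaryl ethers are inert.

Step 14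
Reactants: 20 2-{2-[4-(benzyloxy)-3-(4-{2-[2,5-bis(benzyloxy)phenyl]ethyl}phenoxy)phenyl]ethyl}-6-hydroxybenzoic acid
Product: 21 3-{2-[4-(benzyloxy)-3-(4-{2-[2,5-bis(benzyloxy)phenyl]ethyl}phenoxy)phenyl]ethyl}phenol
Conditions: Cu powder (cat.), quinoline, 190 °C, Ar
Reagents that add atoms: none
Why: Thermal protodecarboxylation of a salicylic acid, in which ipso-protonation ortho to the hydroxyl gives a β-keto-acid-like dienone that loses CO2 (as 6-alkylsalicylic acids do on heating), leaving the hydroxyl meta to the chain.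

Step 15
Reactants: 21 3-{2-[4-(benzyloxy)-3-(4-{2-[2,5-bis(benzyloxy)phenyl]ethyl}phenoxy)phenyl]ethyl}phenol
Product: 22 1-(benzyloxy)-2-(4-{2-[2,5-bis(benzyloxy)phenyl]ethyl}phenoxy)-4-[2-(3-methoxyphenyl)ethyl]benzene
Conditions: MeI, K2CO3, acetone, 50 °C
Reagents that add atoms: iodomethane, CI
Why: Williamson methylation of the only free phenol; every other oxygen is already etherified, so no selectivity question arises.

Step 16
Reactants: 22 1-(benzyloxy)-2-(4-{2-[2,5-bis(benzyloxy)phenyl]ethyl}phenoxy)-4-[2-(3-methoxyphenyl)ethyl]benzene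
Product: 23 2-[2-(4-{2-hydroxy-5-[2-(3-methoxyphenyl)ethyl]phenoxy}phenyl)ethyl]benzene-1,4-diol (CNP0211397.0)
Conditions: H2 (1 atm), 10% Pd/C, degassed EtOAc/MeOH, rt
Reagents that add atoms: none
Why: Hydrogenolysis of the three aryl benzyl ethers over unpoisoned palladium, to which the aryl methyl ether, the diaryl ether and the saturated bridges are inert; the hydroquinone is handled under inert gas to avoid oxidation to the quinone.

**Compound list**

1 | 2,5-dihydroxybenzaldehyde | O=Cc1cc(O)ccc1O | starting material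
2 | 2,5-bis(benzyloxy)benzaldehyde | O=Cc1cc(OCc2ccccc2)ccc1OCc1ccccc1 | intermediate
3 | [2,5-bis(benzyloxy)phenyl]methanol | OCc1cc(OCc2ccccc2)ccc1OCc1ccccc1 | intermediate
4 | {[2,5-bis(benzyloxy)phenyl]methyl}triphenylphosphonium bromide | [Br-].c1ccc(cc1)[P+](Cc1cc(OCc2ccccc2)ccc1OCc1ccccc1)(c1ccccc1)c1ccccc1 | intermediate
5 | 4-(benzyloxy)-3-hydroxybenzaldehyde | O=Cc1ccc(OCc2ccccc2)c(O)c1 | starting material
6 | N-methoxy-N-methyl-2-(triphenylphosphoranylidene)acetamide | CON(C)C(=O)C=P(c1ccccc1)(c1ccccc1)c1ccccc1 | starting material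
7 | (E)-3-[4-(benzyloxy)-3-hydroxyphenyl]-N-methoxy-N-methylprop-2-enamide | CON(C)C(=O)/C=C/c1ccc(OCc2ccccc2)c(O)c1 | intermediate
8 | 4-fluorobenzaldehyde | O=Cc1ccc(F)cc1 | starting material
9 | (E)-3-[4-(benzyloxy)-3-(4-formylphenoxy)phenyl]-N-methoxy-N-methylprop-2-enamide | CON(C)C(=O)/C=C/c1ccc(OCc2ccccc2)c(Oc2ccc(C=O)cc2)c1 | intermediate
10 | {[2,5-bis(benzyloxy)phenyl]methylidene}triphenylphosphorane (ylide) | c1ccc(cc1)P(=Cc1cc(OCc2ccccc2)ccc1OCc1ccccc1)(c1ccccc1)c1ccccc1 | intermediate
11 | (E)-3-[4-(benzyloxy)-3-(4-{2-[2,5-bis(benzyloxy)phenyl]ethenyl}phenoxy)phenyl]-N-methoxy-N-methylprop-2-enamide, E/Z mixture at the stilbene bond (left undefined) | CON(C)C(=O)/C=C/c1ccc(OCc2ccccc2)c(Oc2ccc(C=Cc3cc(OCc4ccccc4)ccc3OCc3ccccc3)cc2)c1 | intermediate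
12 | 3-[4-(benzyloxy)-3-(4-{2-[2,5-bis(benzyloxy)phenyl]ethyl}phenoxy)phenyl]-N-methoxy-N-methylpropanamide | CON(C)C(=O)CCc1ccc(OCc2ccccc2)c(Oc2ccc(CCc3cc(OCc4ccccc4)ccc3OCc3ccccc3)cc2)c1 | intermediate
13 | ethynylmagnesium bromide | C#C[Mg]Br | starting material
14 | 5-[4-(benzyloxy)-3-(4-{2-[2,5-bis(benzyloxy)phenyl]ethyl}phenoxy)phenyl]pent-1-yn-3-one | C#CC(=O)CCc1ccc(OCc2ccccc2)c(Oc2ccc(CCc3cc(OCc4ccccc4)ccc3OCc3ccccc3)cc2)c1 | intermediate
15 | (E)-5-[4-(benzyloxy)-3-(4-{2-[2,5-bis(benzyloxy)phenyl]ethyl}phenoxy)phenyl]-1-ethoxypent-1-en-3-one | CCO/C=C/C(=O)CCc1ccc(OCc2ccccc2)c(Oc2ccc(CCc3cc(OCc4ccccc4)ccc3OCc3ccccc3)cc2)c1 | intermediate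
16 | methyl acetoacetate | COC(=O)CC(C)=O | starting material
17 | methyl 3-(trimethylsilyloxy)but-2-enoate (E drawn) | C/C(O[Si](C)(C)C)=C\C(=O)OC | intermediate
18 | 1-methoxy-1,3-bis(trimethylsilyloxy)buta-1,3-diene | CO/C(O[Si](C)(C)C)=C/C(=C)O[Si](C)(C)C | intermediate
19 | methyl 2-{2-[4-(benzyloxy)-3-(4-{2-[2,5-bis(benzyloxy)phenyl]ethyl}phenoxy)phenyl]ethyl}-6-hydroxybenzoate | COC(=O)c1c(O)cccc1CCc1ccc(OCc2ccccc2)c(Oc2ccc(CCc3cc(OCc4ccccc4)ccc3OCc3ccccc3)cc2)c1 | intermediate
20 | 2-{2-[4-(benzyloxy)-3-(4-{2-[2,5-bis(benzyloxy)phenyl]ethyl}phenoxy)phenyl]ethyl}-6-hydroxybenzoic acid | OC(=O)c1c(O)cccc1CCc1ccc(OCc2ccccc2)c(Oc2ccc(CCc3cc(OCc4ccccc4)ccc3OCc3ccccc3)cc2)c1 | intermediate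
21 | 3-{2-[4-(benzyloxy)-3-(4-{2-[2,5-bis(benzyloxy)phenyl]ethyl}phenoxy)phenyl]ethyl}phenol | Oc1cccc(CCc2ccc(OCc3ccccc3)c(Oc3ccc(CCc4cc(OCc5ccccc5)ccc4OCc4ccccc4)cc3)c2)c1 | intermediate
22 | 1-(benzyloxy)-2-(4-{2-[2,5-bis(benzyloxy)phenyl]ethyl}phenoxy)-4-[2-(3-methoxyphenyl)ethyl]benzene | COc1cccc(CCc2ccc(OCc3ccccc3)c(Oc3ccc(CCc4cc(OCc5ccccc5)ccc4OCc4ccccc4)cc3)c2)c1 | intermediate
23 | 2-[2-(4-{2-hydroxy-5-[2-(3-methoxyphenyl)ethyl]phenoxy}phenyl)ethyl]benzene-1,4-diol | COc1cccc(CCc2ccc(O)c(Oc3ccc(CCc4cc(O)ccc4O)cc3)c2)c1 | target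

**Count**

Total steps: 16.
Longest linear sequence: 12 steps (steps 1, 2, 3, 6, 7, 8, 9, 12, 13, 14, 15, 16, from compound 1).

**Steps most likely to fail**

Step 12. The Lewis acid may strip benzyl ethers or hydrolyse the diene faster than the first C–C bond forms, or the sequence may stall before aromatisation. The fallback gives up the late ring construction and brings ring A in as an intact arene. It sets out from 5, which is olefinated with the ylide from commercial (3-methoxybenzyl)triphenylphosphonium chloride (KOtBu, 2.2 equiv, THF) to give 2-(benzyloxy)-5-[2-(3-methoxyphenyl)ethenyl]phenol F1. SNAr of F1 with 8 (K2CO3, DMF, 120 °C) gives 4-{2-(benzyloxy)-5-[2-(3-methoxyphenyl)ethenyl]phenoxy}benzaldehyde F2. Wittig reaction of F2 with ylide 10, generated from 4 as in step 6, gives 1-(benzyloxy)-2-(4-{2-[2,5-bis(benzyloxy)phenyl]ethenyl}phenoxy)-4-[2-(3-methoxyphenyl)ethenyl]benzene F3. Saturation of both stilbene bonds under the conditions of step 7 returns to the route at 22.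

Step 14. Loss of CO2 may be incomplete at temperatures the benzyl ethers tolerate, or thermal benzyl cleavage or migration may compete. The fallback changes the order and the decarboxylation mechanism. It sets out from 19, which is O-methylated first (MeI, K2CO3, DMF) to give methyl 2-{2-[4-(benzyloxy)-3-(4-{2-[2,5-bis(benzyloxy)phenyl]ethyl}phenoxy)phenyl]ethyl}-6-methoxybenzoate F4. Hydrolysis (KOH, DMSO/H2O, 110 °C, then HCl) gives 2-{2-[4-(benzyloxy)-3-(4-{2-[2,5-bis(benzyloxy)phenyl]ethyl}phenoxy)phenyl]ethyl}-6-methoxybenzoic acid F5. Silver-catalysed protodecarboxylation of this 2,6-disubstituted benzoic acid (Ag2CO3 cat., AcOH cat., DMSO, 120 °C) returns to the route at 22, bypassing 20 and 21.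

Step 7. Benzyl ether hydrogenolysis may run alongside alkene saturation, or the moderated catalyst may stall on the stilbene. The fallback accepts full deprotection and re-protects. It sets out from 11, which is hydrogenated exhaustively (H2, Pd/C, MeOH/EtOAc, no additive) to 3-[3-(4-{2-[2,5-dihydroxyphenyl]ethyl}phenoxy)-4-hydroxyphenyl]-N-methoxy-N-methylpropanamide F6. Re-benzylation of the three phenols (BnBr, K2CO3, DMF, under argon) returns to the route at 12.

**Further compounds**

F1 | step 12 | 2-(benzyloxy)-5-[2-(3-methoxyphenyl)ethenyl]phenol (E/Z mixture) | COc1cccc(C=Cc2ccc(OCc3ccccc3)c(O)c2)c1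
F2 | step 12 | 4-{2-(benzyloxy)-5-[2-(3-methoxyphenyl)ethenyl]phenoxy}benzaldehyde (E/Z mixture) | COc1cccc(C=Cc2ccc(OCc3ccccc3)c(Oc3ccc(C=O)cc3)c2)c1
F3 | step 12 | 1-(benzyloxy)-2-(4-{2-[2,5-bis(benzyloxy)phenyl]ethenyl}phenoxy)-4-[2-(3-methoxyphenyl)ethenyl]benzene (E/Z mixtures) | COc1cccc(C=Cc2ccc(OCc3ccccc3)c(Oc3ccc(C=Cc4cc(OCc5ccccc5)ccc4OCc4ccccc4)cc3)c2)c1
F4 | step 14 | methyl 2-{2-[4-(benzyloxy)-3-(4-{2-[2,5-bis(benzyloxy)phenyl]ethyl}phenoxy)phenyl]ethyl}-6-methoxybenzoate | COC(=O)c1c(OC)cccc1CCc1ccc(OCc2ccccc2)c(Oc2ccc(CCc3cc(OCc4ccccc4)ccc3OCc3ccccc3)cc2)c1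
F5 | step 14 | 2-{2-[4-(benzyloxy)-3-(4-{2-[2,5-bis(benzyloxy)phenyl]ethyl}phenoxy)phenyl]ethyl}-6-methoxybenzoic acid | OC(=O)c1c(OC)cccc1CCc1ccc(OCc2ccccc2)c(Oc2ccc(CCc3cc(OCc4ccccc4)ccc3OCc3ccccc3)cc2)c1
F6 | step 7 | 3-[3-(4-{2-[2,5-dihydroxyphenyl]ethyl}phenoxy)-4-hydroxyphenyl]-N-methoxy-N-methylpropanamide | CON(C)C(=O)CCc1ccc(O)c(Oc2ccc(CCc3cc(O)ccc3O)cc2)c1
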